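(The constants are those of an exercise, and the outcome is calculated.)

We read the flasks 2.5 min after mixing and ask how much of the substrate stands then as bis adduct.

    substrate + reagent → single product + by-product (k1 = 1.97 M⁻¹ s⁻¹)
    reagent + single product → bis adduct + by-product (k2 = 1.27 M⁻¹ s⁻¹)
    reagent + bis adduct → over-reaction product (k3 = 0.329 M⁻¹ s⁻¹)

| flask | substrate | reagent | time |
|---|---|---|---|
| ochre | 14 mM | 20.0 mM | 2.5 min |
| grey | 14 mM | 30.0 mM | 2.5 min |
| teal | 14 mM | 40.0 mM | 2.5 min |
| red | 14 mM | 60.0 mM | 2.5 min |

- "hardly changes" means that all values lie within two and a half points (for a concentration: within two and a half percent of the largest)
- run time (ochre): 2.5 min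

* amount of bis adduct at the end, in percent of the substrate charged for ochre, grey, teal, red, in this order
* the course of these numbers from the first flask to the last (rises all the way / hardly changes / rises, then falls / falls, then rises / falls all the way)

Our own reckoning is a ledger, kept in fractions of the substrate charge.

1. Red is charged with 4.29 of reagent, more than the 3 that the scheme can take per substrate, so the substrate is its limiting reagent.

2. We follow one full charge of substrate through red. Step 1 takes 1 of reagent to make single product, and step 2 takes 1 more to make bis adduct. That leaves 2.29.

3. Step 3 can then take a last 1, turning bis adduct into over-reaction product. The books close with 1.29 of reagent unspent, which is 30.0% of its own charge.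

4. The same entries leave 0.857 after step 2 in teal and 0.143 in grey. Ochre holds 1.43, less than the 2 that the first two entries ask, so its ledger cannot bring the full charge of substrate to bis adduct.

5. We treat step 3 as pseudo-first-order in bis adduct, taking what remains after step 2 as its reagent. We call the drain count the number of half-lives of bis adduct under step 3 that fit into the reading time, with the reagent held at what the first two entries leave. For red it is 2.28, and for teal 0.854.

6. Halving that many times leaves 0.206 of the charge as bis adduct in red and 0.553 in teal. The count has bis adduct present from the start and holds the reagent fixed, though step 3 spends it, so we take these fractions as rough estimates, not as bounds. We expect a rise from ochre, then a fall to red.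

The forecast gives 37.6%, 55.6%, 56.9% and 33.9%, a course that rises, then falls. In its words, “with a large excess the slower third step has time to drain the bis adduct into over-reaction product”. Our estimate for red lies lower than its value.

The simulation gives 37.7%, 55.6%, 56.9% and 34.1%, a course that rises, then falls, and the forecast stands.

With step 3 taken away, red ends at 99.7% bis adduct in place of 34.1%, so that step is the main reason red sits low. The 2.28 half-lives of the drain count gave red an estimate of 0.206, and the flask holds more than that, at 34.1%. In teal, 0.854 half-lives gave an estimate of 0.553, and the flask again holds more, at 56.9%.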